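## The problem

Ring numbering used throughout: C1 is the ring carbonyl, C2 the C–OMe carbon, C3 the aryl-bearing alkene carbon, C4 the spiro carbon, C5 the C(OMe)(aryl) carbon and C6 the oxirane CH2. The target is a cyclopent-2-en-1-one without a single ring hydrogen, whose two aryl groups sit 1,3 to each other with a one-carbon unit on the carbon between them, a pattern that no simple five-carbon building block has. C4 and C5 are adjacent, fully substituted stereocentres, and in the (4R,5R) isomer (3R,4R in oxaspiro numbering) the oxirane oxygen is trans to the C5 methoxy group and cis to the C5 aryl group. Reagent control does not give this relation: an oxidant that attacks an exocyclic C4=C6 alkene should come in anti to the C5 aryl group (or syn to a C5 hydroxyl) and place the oxygen on the wrong face, and C5 has no hydrogen through which an error could be corrected, so the C4–O and C5–O bonds are best set in one anti event. The oxirane is allylic to the enol ether and ionizes easily under acid, any open C4 alkoxide is a β-alkoxide of the ketone (retro-aldol), and the phenol para to C5 can expel the C5 methoxy group under strong base (quinone methide), so the end game must be short and close to neutral. The enabling feature is the chain of six carbons C1–C6 with oxygen on C1, C2 and C4, in a 4-oxy-5-methoxycyclopent-2-enone whose two oxygens are trans. Tying the C4 oxygen back to C3 gives the six-membered ring O–C3–C2–C1–C5–C4, a 4H-pyran-4-one, and the target ring is what photochemical ring contraction of that pyranone with capture of methanol should give. The pyranone carbons and three of its oxygens are those of kojic acid.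

## Retrosynthesis

**11 from 10.** The two phenols are masked as silyl ethers in 10. The cut is two O–Si bonds, which buffered fluoride should cleave without touching the oxirane or the C5 ether. No skeletal change is involved.

**10 from 9.** The oxirane C6–O bond is cut. Precursor 9 carries the C4 hydroxyl and a sulfonate on C6, so the forward reaction is a 3-exo-tet displacement that leaves the C4–O bond, and with it the C4 configuration, untouched. This is preferred over epoxidation of a C4=C6 alkene, which would have to set C4 at this stage and should do so with the wrong sense. The sulfonate is a camphorsulfonate so that it also serves as the resolving group.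

**9 from 7 through 8 (key disconnection).** The C3–C4 bond and the C5–OMe bond are cut and the C4 oxygen is joined to C3. This turns the cyclopentenone into the flat 4-pyranone 7, which has no stereocentre in the ring. In the forward sense, excitation of 7 should close the C3–C4 bond to give the oxirane-bridged oxyallyl zwitterion 8. The alcohol solvent should add at C5 anti to the bridge, and the enol so formed should open the bridge at C3. Ring, both stereocentres in the correct trans relation, enone and enol ether would arise in one operation. The step must capture the solvent at the aryl-bearing terminus of 8 and not at the methoxy-bearing one. It cannot fix the absolute sense. Because the sulfonate of 7 carries a fixed (1S)-camphor unit, the two mirror-image ring systems arise as a pair of diastereomers, and 9 is obtained by separating it from the one with the opposite ring configuration.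

**7 from 5 and 6.** The S–O bond of the sulfonate is cut. Primary alcohol 5 and commercial sulfonyl chloride 6 result.

**5 from 3 and 4.** Both aryl–pyranone bonds are cut. Because the two aryl groups are identical, one twofold Suzuki–Miyaura coupling of dibromide 3 with boronic acid 4 should install both.

**3 from 2 from 1.** The O–Me bond and the two C–Br bonds are cut. Kojic acid 1 has exactly two ring C–H positions, C3 and C6 of the pyranone, so exhaustive bromination to 2 has no regiochemical ambiguity. The acidic enol hydroxyl is then methylated in the presence of the primary alcohol.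

## Roads not taken

Alternative 1: the most obvious cut is at C1–C5 and C2–C3. A twofold Claisen condensation of a 1,3-diarylacetone with an oxalate diester gives 3,5-bis[4-(benzyloxy)phenyl]cyclopentane-1,2,4-trione A1. Hydroxylation at C5 and two O-methylations would give (5R)-3,5-bis[4-(benzyloxy)phenyl]-2,5-dimethoxycyclopent-2-ene-1,4-dione A2. The forward key step is a Corey–Chaykovsky methylene transfer to the C4 carbonyl of A2, anti to the C5 aryl group.
- The ring forms in one step, but the difficulty is only moved. In A2 the C4 carbonyl is a vinylogous ester and lies between two aryl-bearing carbons, so the ylide should prefer C1.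
- The absolute configuration at C5 would have to come from oxidation of an enol whose two flanks differ only remotely.
- Several functional-group adjustments on three similar carbonyl groups follow a one-step ring synthesis.

Alternative 2: cut at C4–C5. The allenyl 1,2-diketone 1,4-bis[4-(tert-butyldimethylsilyloxy)phenyl]-1-methoxyhexa-4,5-diene-2,3-dione A3 would cyclize through its enol (Nazarov-type 4π closure, or 5-endo-dig Michael addition) under a chiral bifunctional amine catalyst. The product would be (5R)-3,5-bis[4-(tert-butyldimethylsilyloxy)phenyl]-2-hydroxy-5-methoxy-4-methylidenecyclopent-2-en-1-one A4, to be followed by O-methylation and epoxidation of the exocyclic alkene.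
- C5 would be set by catalysis, which is an advantage.
- The epoxidation must then place oxygen syn to the C5 aryl group. Steric approach control should place it anti, which gives the C4 epimer, and no directing group lies on the required face.
- A3 needs a long run-up, which gives away the gain of the cyclization.

Alternative 3: cut at C3–C4 again, but in the ground-state manifold. O-methylation of a 5-hydroxypyranone at the carbonyl oxygen and deprotonation would give 2,5-bis[4-(tert-butyldimethylsilyloxy)phenyl]-6-(hydroxymethyl)-4-methoxypyrylium-3-olate A5. Visible-light valence isomerization would give the epoxy ketone (1R,5S)-1,4-bis[4-(tert-butyldimethylsilyloxy)phenyl]-5-(hydroxymethyl)-3-methoxy-6-oxabicyclo[3.1.0]hex-3-en-2-one A6. A Payne rearrangement would move the oxirane to the spiro position with inversion at C4 and free the C5 oxygen, giving (3R,4R)-4,7-bis[4-(tert-butyldimethylsilyloxy)phenyl]-4-hydroxy-6-methoxy-1-oxaspiro[2.4]hept-6-en-5-one A7, whose tertiary hydroxyl would then be methylated.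
- It gives the same trans relation and has no ambiguity in the site of solvent capture.
- The Payne equilibrium between A6 and A7 has no clear bias, and methylation would partition between a primary and a hindered tertiary alkoxide.
- It needs a protecting group on the 5-hydroxyl through the coupling, and it has no leaving group that could double as a resolving handle.
- The chosen plan reaches the same bond set in fewer steps.

Key step: step 5

Assumption: 9 and the diastereomer that forms beside it in step 5 differ only in the configuration of the two new ring stereocentres relative to the fixed camphor unit. Which of the two separated isomers is 9 would be assigned by X-ray analysis, with the camphor unit as internal reference.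

Assumption: the CIP descriptors of 9 and of the fallback and alternative compounds refer to the cyclopentenone numbering given above.

## Route

Step 1
Reactants: 1 kojic acid (5-hydroxy-2-(hydroxymethyl)-4H-pyran-4-one)
Product: 2 3,6-dibromo-5-hydroxy-2-(hydroxymethyl)-4H-pyran-4-one
Conditions: NBS (2.1 equiv), MeCN, 0 °C to rt
Reagents that add atoms: N-bromosuccinimide, O=C1CCC(=O)N1Br
Why: Electrophilic bromination at the only two ring C–H positions: C6 is ortho to the enolic hydroxyl (the usual site of electrophilic substitution of kojic acid) and C3 is the α-carbon of the vinylogous ester, the usual site for 4-pyranones. No stereocentre is formed.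

Step 2
Reactants: 2 3,6-dibromo-5-hydroxy-2-(hydroxymethyl)-4H-pyran-4-one
Product: 3 3,6-dibromo-2-(hydroxymethyl)-5-methoxy-4H-pyran-4-one
Conditions: MeI (1.2 equiv), K2CO3, acetone, rt
Reagents that add atoms: iodomethane, CI
Why: Williamson O-methylation of the acidic enolic hydroxyl (a vinylogous acid); K2CO3 should not deprotonate the primary alcohol, which stays free. This methoxy group becomes the C2 methoxy group of the target.

Step 3
Reactants: 3 3,6-dibromo-2-(hydroxymethyl)-5-methoxy-4H-pyran-4-one; 4 [4-(tert-butyldimethylsilyloxy)phenyl]boronic acid (2.5 equiv)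
Product: 5 3,6-bis[4-(tert-butyldimethylsilyloxy)phenyl]-2-(hydroxymethyl)-5-methoxy-4H-pyran-4-one
Conditions: Pd(OAc)2 (5 mol %), SPhos (10 mol %), K3PO4, toluene/H2O 10:1, 80 °C
Reagents that add atoms: none
Why: Twofold Suzuki–Miyaura coupling; the C6 bromide is a vinylogous acyl bromide and the C3 bromide an α-bromo enone, both ready for oxidative addition. The two aryl groups of the target are identical, so one operation should install both; the free primary alcohol is tolerated.

Step 4
Reactants: 5 3,6-bis[4-(tert-butyldimethylsilyloxy)phenyl]-2-(hydroxymethyl)-5-methoxy-4H-pyran-4-one; 6 (1S)-(+)-10-camphorsulfonyl chloride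
Product: 7 {3,6-bis[4-(tert-butyldimethylsilyloxy)phenyl]-5-methoxy-4-oxo-4H-pyran-2-yl}methyl (1S)-10-camphorsulfonate
Conditions: Et3N, DMAP (cat.), CH2Cl2, −20 °C, short reaction time
Reagents that add atoms: none
Why: Sulfonylation of the primary alcohol. The ester is the leaving group for step 6 and the resolving group for step 5. Low temperature should limit displacement of the activated sulfonate by chloride.

Step 5
Reactants: 7 {3,6-bis[4-(tert-butyldimethylsilyloxy)phenyl]-5-methoxy-4-oxo-4H-pyran-2-yl}methyl (1S)-10-camphorsulfonate
Product: 9 (4R,5R)-3,5-bis[4-(tert-butyldimethylsilyloxy)phenyl]-4-hydroxy-2,5-dimethoxy-4-{[(1S)-10-camphorsulfonyloxy]methyl}cyclopent-2-en-1-one, via oxyallyl zwitterion 8 (not isolated)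
Conditions: hν (350 nm, Pyrex, flow cell), MeOH (degassed, 5 mM), 0 °C, partial conversion per pass; then chromatography or crystallization to isolate 9 from the diastereomer of opposite ring configuration
Reagents that add atoms: methanol, CO
Why: Excitation of the cross-conjugated dienone of 7 should trigger the disrotatory 4π electrocyclization known for 4H-pyran-4-ones (a bond between the two carbons that flank the ring oxygen, the oxygen analogue of the type A cyclohexadienone rearrangement); this closes the cyclopentene ring and gives the oxirane-bridged 2-oxidoallyl cation 8. Methanol should add to the allyl terminus that carries the aryl group, from the face opposite the oxirane bridge, and the α-methoxy enol so formed should open the benzylic oxirane C–O bond by β-elimination, which leaves the former ring oxygen on C4 and the enone double bond between C2 and C3. The closest known reaction type is the photochemical ring contraction of alkyl-substituted 4-pyranones in alcohols to trans-4-hydroxy-5-alkoxycyclopent-2-enones. C5 is controlled by the anti approach of methanol to the bridged cation and C4 keeps its oxygen on the bridged face, so the C4 oxygen and the C5 methoxy group should come out trans, as in the target. The flat pyranone has no facial bias, so both mirror-image ring systems should form; the (1S)-camphorsulfonate makes them a pair of diastereomers, from which 9 is isolated while the isomer of (4S,5S) ring configuration is set aside. The selectivity the step needs is capture at the aryl-bearing terminus and not at the methoxy-bearing one: the 4-silyloxyphenyl group stabilizes positive charge at least as well as methoxy, the adduct of the wrong capture is an allylic mixed ketal of an enol that can re-ionize to 8 and whose onward oxirane opening is slowed by the sulfonyloxymethyl-bearing carbon, and the adduct of the right capture is drained at once by opening of the benzylic C–O bond. Low conversion per pass should limit secondary photolysis of the enone product and the competing walk of the oxirane in 8 to a 2-pyranone.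

Step 6
Reactants: 9 (4R,5R)-3,5-bis[4-(tert-butyldimethylsilyloxy)phenyl]-4-hydroxy-2,5-dimethoxy-4-{[(1S)-10-camphorsulfonyloxy]methyl}cyclopent-2-en-1-one
Product: 10 (3R,4R)-4,7-bis[4-(tert-butyldimethylsilyloxy)phenyl]-4,6-dimethoxy-1-oxaspiro[2.4]hept-6-en-5-one
Conditions: NaH (1.1 equiv), THF, 0 °C
Reagents that add atoms: none
Why: Intramolecular Williamson (3-exo-tet) closure: the C4 alkoxide displaces the primary sulfonate, and the C4–O bond is not touched, so the configuration of C4 is kept. 9 has no acidic C–H next to the ketone, and the fast irreversible closure should outrun retro-aldol opening of the alkoxide.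

Step 7
Reactants: 10 (3R,4R)-4,7-bis[4-(tert-butyldimethylsilyloxy)phenyl]-4,6-dimethoxy-1-oxaspiro[2.4]hept-6-en-5-one
Product: 11 (3R,4R)-4,7-bis(4-hydroxyphenyl)-4,6-dimethoxy-1-oxaspiro[2.4]hept-6-en-5-one (CNP0504072.1)
Conditions: TBAF (2.2 equiv), AcOH (2.5 equiv), THF, 0 °C
Reagents that add atoms: none
Why: Fluoride cleavage of the two aryl silyl ethers. The acetic acid buffer keeps the phenols protonated, which should protect the oxirane from alkoxide attack and the C5 methyl ether from quinone methide formation; no stereocentre is touched.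

## Compound list

1 | kojic acid (5-hydroxy-2-(hydroxymethyl)-4H-pyran-4-one) | OCc1cc(=O)c(O)co1 | starting material
2 | 3,6-dibromo-5-hydroxy-2-(hydroxymethyl)-4H-pyran-4-one | OCc1oc(Br)c(O)c(=O)c1Br | intermediate
3 | 3,6-dibromo-2-(hydroxymethyl)-5-methoxy-4H-pyran-4-one | COc1c(Br)oc(CO)c(Br)c1=O | intermediate
4 | [4-(tert-butyldimethylsilyloxy)phenyl]boronic acid | CC(C)(C)[Si](C)(C)Oc1ccc(B(O)O)cc1 | starting material
5 | 3,6-bis[4-(tert-butyldimethylsilyloxy)phenyl]-2-(hydroxymethyl)-5-methoxy-4H-pyran-4-one | COc1c(-c2ccc(O[Si](C)(C)C(C)(C)C)cc2)oc(CO)c(-c2ccc(O[Si](C)(C)C(C)(C)C)cc2)c1=O | intermediate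
6 | (1S)-(+)-10-camphorsulfonyl chloride | ClS(=O)(=O)C[C@@]12C(=O)C[C@@H](CC1)C2(C)C | starting material
7 | {3,6-bis[4-(tert-butyldimethylsilyloxy)phenyl]-5-methoxy-4-oxo-4H-pyran-2-yl}methyl (1S)-10-camphorsulfonate | COc1c(-c2ccc(O[Si](C)(C)C(C)(C)C)cc2)oc(COS(=O)(=O)C[C@@]34C(=O)C[C@@H](CC3)C4(C)C)c(-c2ccc(O[Si](C)(C)C(C)(C)C)cc2)c1=O | intermediate
8 | oxirane-bridged 2-oxidoallyl cation (6-oxabicyclo[3.1.0]hexenyl zwitterion) from 7, drawn as the stereoisomer that leads to 9; its ring antipode forms as well | COC1=C([O-])[C+](c2ccc(O[Si](C)(C)C(C)(C)C)cc2)[C@@]2(COS(=O)(=O)C[C@@]34C(=O)C[C@@H](CC3)C4(C)C)O[C@@]12c1ccc(O[Si](C)(C)C(C)(C)C)cc1 | intermediate (not isolated)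
9 | (4R,5R)-3,5-bis[4-(tert-butyldimethylsilyloxy)phenyl]-4-hydroxy-2,5-dimethoxy-4-{[(1S)-10-camphorsulfonyloxy]methyl}cyclopent-2-en-1-one | COC1=C(c2ccc(O[Si](C)(C)C(C)(C)C)cc2)[C@@](O)(COS(=O)(=O)C[C@@]34C(=O)C[C@@H](CC3)C4(C)C)[C@](OC)(c2ccc(O[Si](C)(C)C(C)(C)C)cc2)C1=O | intermediate
10 | (3R,4R)-4,7-bis[4-(tert-butyldimethylsilyloxy)phenyl]-4,6-dimethoxy-1-oxaspiro[2.4]hept-6-en-5-one | COC1=C(c2ccc(O[Si](C)(C)C(C)(C)C)cc2)[C@@]2(CO2)[C@](OC)(c2ccc(O[Si](C)(C)C(C)(C)C)cc2)C1=O | intermediate
11 | (3R,4R)-4,7-bis(4-hydroxyphenyl)-4,6-dimethoxy-1-oxaspiro[2.4]hept-6-en-5-one | COC1=C(c2ccc(O)cc2)[C@@]2(CO2)[C@](OC)(c2ccc(O)cc2)C1=O | target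

## Step count and least certain steps

Total steps: 7. Longest linear sequence: 7 steps, from kojic acid 1.

**Step 5 (key step).** The most likely failure is capture of the solvent at the methoxy-bearing terminus of the unsymmetrical cation. An alkoxy group concentrates positive charge on its own carbon, so a ketal could form and the oxirane would then open in the other direction. Lesser risks are the oxirane walk to a 2-pyranone, secondary photolysis of the product, and weak differentiation of the two diastereomers by the remote camphor unit on separation.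

The fallback reverses the electronic bias of the cation instead of changing the irradiation. It sets out from 2 and comes back at 9.
- The acidic 5-hydroxyl of 2 is acylated (pivaloyl chloride, Et3N, CH2Cl2, −20 °C) to 3,6-dibromo-2-(hydroxymethyl)-5-(pivaloyloxy)-4H-pyran-4-one F1.
- F1 is coupled twice with 4 as in step 3 to 3,6-bis[4-(tert-butyldimethylsilyloxy)phenyl]-2-(hydroxymethyl)-5-(pivaloyloxy)-4H-pyran-4-one F2.
- F2 is sulfonylated with 6 as in step 4 to {3,6-bis[4-(tert-butyldimethylsilyloxy)phenyl]-4-oxo-5-(pivaloyloxy)-4H-pyran-2-yl}methyl (1S)-10-camphorsulfonate F3.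
- An acyloxy group is a far weaker π-donor than methoxy, so on irradiation of F3 in methanol the charge of the cation should sit on the benzylic terminus and the solvent should add there. After separation of the diastereomers this gives (4R,5R)-3,5-bis[4-(tert-butyldimethylsilyloxy)phenyl]-4-hydroxy-5-methoxy-1-oxo-4-{[(1S)-10-camphorsulfonyloxy]methyl}cyclopent-2-en-2-yl pivalate F4.
- Pyrrolidine in THF at 0 °C cleaves the enol ester to the diosphenol (4R,5R)-3,5-bis[4-(tert-butyldimethylsilyloxy)phenyl]-2,4-dihydroxy-5-methoxy-4-{[(1S)-10-camphorsulfonyloxy]methyl}cyclopent-2-en-1-one F5. The neopentyl-type sulfonate should survive.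
- Me3SiCHN2 in MeOH/toluene methylates the acidic enol of F5 selectively and gives 9.

**Step 1.** The second bromination may stall, because C3 is less activated once C6 carries bromine, and excess NBS may oxidize the free enol.

The fallback halogenates in two separate operations with the enol masked in between. It sets out from 1 and comes back at 5.
- Iodination (I2, Na2CO3, H2O) at the enol-activated position gives 5-hydroxy-2-(hydroxymethyl)-6-iodo-4H-pyran-4-one F6.
- O-methylation (MeI, K2CO3, acetone) gives 2-(hydroxymethyl)-6-iodo-5-methoxy-4H-pyran-4-one F7.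
- Bromination of the one remaining ring C–H (NBS, MeCN) gives 3-bromo-2-(hydroxymethyl)-6-iodo-5-methoxy-4H-pyran-4-one F8.
- F8 is coupled with 4 under the conditions of step 3, where iodide and bromide both react, to give 5.

**Step 3.** The aryl silyl ethers may be lost in the basic aqueous medium at 80 °C, and the second coupling at the hindered C3 bromide may be slow.

The fallback moves the silylation behind the coupling, so the coupling can be forced without regard to protecting groups. It sets out from 3 and comes back at 5.
- 3 is coupled with (4-hydroxyphenyl)boronic acid (Pd(OAc)2, SPhos, K3PO4, dioxane/H2O, 100 °C) to 3,6-bis(4-hydroxyphenyl)-2-(hydroxymethyl)-5-methoxy-4H-pyran-4-one F9.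
- All three hydroxyls are silylated (TBSCl, imidazole, DMF) to 3,6-bis[4-(tert-butyldimethylsilyloxy)phenyl]-2-[(tert-butyldimethylsilyloxy)methyl]-5-methoxy-4H-pyran-4-one F10.
- PPTS in MeOH cleaves only the primary alkyl silyl ether, since aryl silyl ethers are much more stable to acid, and gives 5.

**Step 4.** Chloride set free in the sulfonylation may displace the activated sulfonate (a vinylogous α-keto position), which would remove the resolving group.

The fallback forms the C–O bond of the sulfonate by substitution at carbon, with the halide removed as an insoluble silver salt. It sets out from 5 and comes back at 7.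
- 5 is converted (CBr4, PPh3, CH2Cl2, 0 °C) to 2-(bromomethyl)-3,6-bis[4-(tert-butyldimethylsilyloxy)phenyl]-5-methoxy-4H-pyran-4-one F11.
- F11 is treated with silver (1S)-10-camphorsulfonate, AgO3SC10H15O, in MeCN in the dark to give 7.

## Further compounds

F1 | step 5 | 3,6-dibromo-2-(hydroxymethyl)-5-(pivaloyloxy)-4H-pyran-4-one | CC(C)(C)C(=O)Oc1c(Br)oc(CO)c(Br)c1=O
F2 | step 5 | 3,6-bis[4-(tert-butyldimethylsilyloxy)phenyl]-2-(hydroxymethyl)-5-(pivaloyloxy)-4H-pyran-4-one | CC(C)(C)C(=O)Oc1c(-c2ccc(O[Si](C)(C)C(C)(C)C)cc2)oc(CO)c(-c2ccc(O[Si](C)(C)C(C)(C)C)cc2)c1=O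
F3 | step 5 | {3,6-bis[4-(tert-butyldimethylsilyloxy)phenyl]-4-oxo-5-(pivaloyloxy)-4H-pyran-2-yl}methyl (1S)-10-camphorsulfonate | CC(C)(C)C(=O)Oc1c(-c2ccc(O[Si](C)(C)C(C)(C)C)cc2)oc(COS(=O)(=O)C[C@@]34C(=O)C[C@@H](CC3)C4(C)C)c(-c2ccc(O[Si](C)(C)C(C)(C)C)cc2)c1=O
F4 | step 5 | (4R,5R)-3,5-bis[4-(tert-butyldimethylsilyloxy)phenyl]-4-hydroxy-5-methoxy-1-oxo-4-{[(1S)-10-camphorsulfonyloxy]methyl}cyclopent-2-en-2-yl pivalate | CC(C)(C)C(=O)OC1=C(c2ccc(O[Si](C)(C)C(C)(C)C)cc2)[C@@](O)(COS(=O)(=O)C[C@@]34C(=O)C[C@@H](CC3)C4(C)C)[C@](OC)(c2ccc(O[Si](C)(C)C(C)(C)C)cc2)C1=O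
F5 | step 5 | (4R,5R)-3,5-bis[4-(tert-butyldimethylsilyloxy)phenyl]-2,4-dihydroxy-5-methoxy-4-{[(1S)-10-camphorsulfonyloxy]methyl}cyclopent-2-en-1-one | OC1=C(c2ccc(O[Si](C)(C)C(C)(C)C)cc2)[C@@](O)(COS(=O)(=O)C[C@@]34C(=O)C[C@@H](CC3)C4(C)C)[C@](OC)(c2ccc(O[Si](C)(C)C(C)(C)C)cc2)C1=O
F6 | step 1 | 5-hydroxy-2-(hydroxymethyl)-6-iodo-4H-pyran-4-one | OCc1cc(=O)c(O)c(I)o1
F7 | step 1 | 2-(hydroxymethyl)-6-iodo-5-methoxy-4H-pyran-4-one | COc1c(I)oc(CO)cc1=O
F8 | step 1 | 3-bromo-2-(hydroxymethyl)-6-iodo-5-methoxy-4H-pyran-4-one | COc1c(I)oc(CO)c(Br)c1=O
F9 | step 3 | 3,6-bis(4-hydroxyphenyl)-2-(hydroxymethyl)-5-methoxy-4H-pyran-4-one | COc1c(-c2ccc(O)cc2)oc(CO)c(-c2ccc(O)cc2)c1=O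
F10 | step 3 | 3,6-bis[4-(tert-butyldimethylsilyloxy)phenyl]-2-[(tert-butyldimethylsilyloxy)methyl]-5-methoxy-4H-pyran-4-one | COc1c(-c2ccc(O[Si](C)(C)C(C)(C)C)cc2)oc(CO[Si](C)(C)C(C)(C)C)c(-c2ccc(O[Si](C)(C)C(C)(C)C)cc2)c1=O
F11 | step 4 | 2-(bromomethyl)-3,6-bis[4-(tert-butyldimethylsilyloxy)phenyl]-5-methoxy-4H-pyran-4-one | COc1c(-c2ccc(O[Si](C)(C)C(C)(C)C)cc2)oc(CBr)c(-c2ccc(O[Si](C)(C)C(C)(C)C)cc2)c1=O
A1 | alternative 1 | 3,5-bis[4-(benzyloxy)phenyl]cyclopentane-1,2,4-trione | O=C1C(=O)C(c2ccc(OCc3ccccc3)cc2)C(=O)C1c1ccc(OCc2ccccc2)cc1
A2 | alternative 1 | (5R)-3,5-bis[4-(benzyloxy)phenyl]-2,5-dimethoxycyclopent-2-ene-1,4-dione | COC1=C(c2ccc(OCc3ccccc3)cc2)C(=O)[C@](OC)(c2ccc(OCc3ccccc3)cc2)C1=O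
A3 | alternative 2 | 1,4-bis[4-(tert-butyldimethylsilyloxy)phenyl]-1-methoxyhexa-4,5-diene-2,3-dione (racemic at C1) | COC(c1ccc(O[Si](C)(C)C(C)(C)C)cc1)C(=O)C(=O)C(=C=C)c1ccc(O[Si](C)(C)C(C)(C)C)cc1
A4 | alternative 2 | (5R)-3,5-bis[4-(tert-butyldimethylsilyloxy)phenyl]-2-hydroxy-5-methoxy-4-methylidenecyclopent-2-en-1-one | OC1=C(c2ccc(O[Si](C)(C)C(C)(C)C)cc2)C(=C)[C@](OC)(c2ccc(O[Si](C)(C)C(C)(C)C)cc2)C1=O
A5 | alternative 3 | 2,5-bis[4-(tert-butyldimethylsilyloxy)phenyl]-6-(hydroxymethyl)-4-methoxypyrylium-3-olate | COc1c(-c2ccc(O[Si](C)(C)C(C)(C)C)cc2)c(CO)[o+]c(-c2ccc(O[Si](C)(C)C(C)(C)C)cc2)c1[O-]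
A6 | alternative 3 | (1R,5S)-1,4-bis[4-(tert-butyldimethylsilyloxy)phenyl]-5-(hydroxymethyl)-3-methoxy-6-oxabicyclo[3.1.0]hex-3-en-2-one | COC1=C(c2ccc(O[Si](C)(C)C(C)(C)C)cc2)[C@@]2(CO)O[C@@]2(c2ccc(O[Si](C)(C)C(C)(C)C)cc2)C1=O
A7 | alternative 3 | (3R,4R)-4,7-bis[4-(tert-butyldimethylsilyloxy)phenyl]-4-hydroxy-6-methoxy-1-oxaspiro[2.4]hept-6-en-5-one | COC1=C(c2ccc(O[Si](C)(C)C(C)(C)C)cc2)[C@@]2(CO2)[C@](O)(c2ccc(O[Si](C)(C)C(C)(C)C)cc2)C1=O
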